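**Plan**

Numbering: drimane locants for the decalin (ring A = C1–C5 and C10, ring B = C5–C10, C11 = the benzylic CH) and primed locants for the arene (C1' carries C11, C2' the sulfate, C3' the formyl group).
Cuts: the O–S and C3'–CHO bonds on the arene; C9=C11 (back to a C9 ketone and a benzyl nucleophile); C1–C10 of ring A; and C4–C5 (aryl to quaternary carbon).
Enabling feature: ring B carries methyl groups on C8 and C10 on either side of the sp2 carbon C9, so it is a disguised 2,6-dimethylphenol with its oxygen on C9. A C4–C3–C2–C1 chain hanging from C5 can therefore alkylate the methyl-bearing ortho carbon C10. A triflyloxy group on C6, the second oxygen of a hydroquinone, blocks the para carbon and is deleted afterwards.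
Forward order: ring B starts as 2,6-dimethylhydroquinone; C4 with both methyls is joined to C5 by lactone formation and the chain is extended to C1–I; ring A then closes with dearomatisation of ring B; ring B is reduced, the benzyl fragment is added at C9, and the arene is formylated, sulfated and unmasked.
Stereochemistry: C10 comes from the chiral ammonium counter-ion in the ring closure; C5 and C8 from hydrogen delivery to the face opposite the C10 methyl; the E alkene from a syn elimination in which the aryl group turns away from quaternary C10.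

Key step: step 8

Assumption: the target is drawn as the free hydrogen sulfate, so 30 and 31 are written in that form although they would be handled as salts and the acid liberated on an H+-form resin; the sense of induction of the cinchona-derived ion pair cannot be predicted, and one of the two pseudoenantiomeric salts is chosen so that the (S)-dienone is favoured.

Step 1
Reactants: 1 2,6-dimethylbenzene-1,4-diol; 2 3-methylbut-2-enoic acid
Product: 3 6-hydroxy-4,4,5,7-tetramethylchroman-2-one
Conditions: MeSO3H, 70 °C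
Reagents that add atoms: none
Why: Acid-mediated Friedel–Crafts alkylation with lactonisation (the trimethyl-lock lactone synthesis): the two free ring positions of 1 are equivalent and lie next to the unhindered hydroxyl, so the new bond forms between that oxygen and a ring methyl, which creates C4–C5 with both C4 methyls in place and leaves the hindered C9 hydroxyl free.

Step 2
Reactants: 3 6-hydroxy-4,4,5,7-tetramethylchroman-2-one
Product: 4 6-(methoxymethoxy)-4,4,5,7-tetramethylchroman-2-one
Conditions: MOMCl, i-Pr2NEt, Bu4NI (cat.), CH2Cl2, 0 → 40 °C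
Reagents that add atoms: chloromethyl methyl ether, COCCl
Why: O-Alkylation of the remaining phenol gives a MOM ether that should survive hydride, ylide, triflation and hydrozirconation and come off with dilute acid.

Step 3
Reactants: 4 6-(methoxymethoxy)-4,4,5,7-tetramethylchroman-2-one
Product: 5 6-(methoxymethoxy)-4,4,5,7-tetramethylchroman-2-ol (racemic lactol)
Conditions: i-Bu2AlH (1.1 equiv), CH2Cl2, −78 °C
Reagents that add atoms: none
Why: Partial reduction of an aryl lactone to the lactol with one equivalent of i-Bu2AlH at low temperature, the tetrahedral aluminate being stable until work-up.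

Step 4
Reactants: 5 6-(methoxymethoxy)-4,4,5,7-tetramethylchroman-2-ol
Product: 7 4-(methoxymethoxy)-3,5-dimethyl-2-(2-methylpent-4-en-2-yl)phenol, via ring-opened hydroxy aldehyde 6 (not isolated)
Conditions: Ph3PCH3Br, KOt-Bu (3 equiv each), THF, 0 °C → rt
Reagents that add atoms: methyltriphenylphosphonium bromide, C[P+](c1ccccc1)(c1ccccc1)c1ccccc1.[Br-]
Why: Wittig methylenation of the lactol through its ring-opened phenoxide aldehyde 6 adds C1 as a terminal alkene carbon and releases the C6 oxygen as a free phenol.

Step 5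
Reactants: 7 4-(methoxymethoxy)-3,5-dimethyl-2-(2-methylpent-4-en-2-yl)phenol
Product: 8 4-(methoxymethoxy)-3,5-dimethyl-2-(2-methylpent-4-en-2-yl)phenyl trifluoromethanesulfonate
Conditions: Tf2O, pyridine, CH2Cl2, 0 °C
Reagents that add atoms: trifluoromethanesulfonic anhydride, O=S(=O)(OS(=O)(=O)C(F)(F)F)C(F)(F)F
Why: O-Sulfonylation of the phenol with Tf2O and pyridine installs the group that will block C6 in the ring closure and can later be removed reductively.

Step 6
Reactants: 8 4-(methoxymethoxy)-3,5-dimethyl-2-(2-methylpent-4-en-2-yl)phenyl trifluoromethanesulfonate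
Product: 10 2-(5-iodo-2-methylpentan-2-yl)-4-(methoxymethoxy)-3,5-dimethylphenyl trifluoromethanesulfonate, via alkylzirconocene chloride 9 (not isolated)
Conditions: Cp2Zr(H)Cl, THF, rt; then I2, 0 °C
Reagents that add atoms: iodine, II
Why: Hydrozirconation places zirconium on the terminal carbon of the monosubstituted alkene (sterically controlled anti-Markovnikov addition), and iodinolysis of the C–Zr bond should give the primary iodide at C1 without touching the aryl triflate or the acetal.

Step 7
Reactants: 10 2-(5-iodo-2-methylpentan-2-yl)-4-(methoxymethoxy)-3,5-dimethylphenyl trifluoromethanesulfonate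
Product: 11 4-hydroxy-2-(5-iodo-2-methylpentan-2-yl)-3,5-dimethylphenyl trifluoromethanesulfonate
Conditions: HCl (cat.), MeOH, 40 °C
Reagents that add atoms: none
Why: Acid-catalysed acetal exchange with methanol removes the MOM group, while the aryl triflate and the primary iodide are inert to dilute acid.

Step 8
Reactants: 11 4-hydroxy-2-(5-iodo-2-methylpentan-2-yl)-3,5-dimethylphenyl trifluoromethanesulfonate
Product: 13 (4aS)-3,4a,8,8-tetramethyl-4-oxo-4,4a,5,6,7,8-hexahydronaphthalen-1-yl trifluoromethanesulfonate, via chiral ammonium phenoxide ion pair 12 (not isolated)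
Conditions: O-allyl-N-(9-anthracenylmethyl)cinchonidinium or -cinchoninium bromide (10 mol %, pseudoenantiomer giving (S)-13), powdered K3PO4, toluene (0.01 M), −20 → 0 °C
Reagents that add atoms: none
Why: Proposed new method: solid K3PO4 deprotonates the phenol, the phenoxide enters toluene as ion pair 12 with the cinchona-derived cation, and its methyl-bearing ortho carbon C10 displaces iodide from C1 in an intramolecular SN2 reaction, giving a cyclohexa-2,4-dienone that cannot re-aromatise because C10 is now quaternary. The closest known reactions are the racemic base-mediated ortho-C-alkylative dearomatisation of 2,6-disubstituted phenoxides and the chiral-ammonium phase-transfer alkylation of enolates. Ring A closes in the 6-exo-tet mode. The new stereocentre C10 has no substrate bias and must be set by the chiral cation, which is expected to cover one face of the planar phenoxide within the tight ion pair in a non-polar solvent. The step needs C-alkylation at C10 rather than at the para carbon C6 or at oxygen: the triflyloxy group on C6 makes ipso attack there sterically and electronically unfavourable, intramolecular O-alkylation would need an eight-membered ring, and high dilution suppresses intermolecular O-alkylation.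

Step 9
Reactants: 13 (4aS)-3,4a,8,8-tetramethyl-4-oxo-4,4a,5,6,7,8-hexahydronaphthalen-1-yl trifluoromethanesulfonate
Product: 14 (8aS)-2,5,5,8a-tetramethyl-6,7,8,8a-tetrahydronaphthalen-1(5H)-one
Conditions: Pd(OAc)2 (cat.), PPh3, HCO2H, Et3N, DMF, 60 °C
Reagents that add atoms: none
Why: Palladium-catalysed formate reduction of the enol triflate (oxidative addition into C–OTf, formate-to-hydride exchange with loss of CO2, reductive elimination) replaces the blocking group on C6 by hydrogen and should leave the dienone untouched.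

Step 10
Reactants: 14 (8aS)-2,5,5,8a-tetramethyl-6,7,8,8a-tetrahydronaphthalen-1(5H)-one
Product: 15 (2S,4aS,8aS)-2,5,5,8a-tetramethyloctahydronaphthalen-1(2H)-one
Conditions: H2 (20 bar), Pd/C, EtOAc, rt
Reagents that add atoms: none
Why: Heterogeneous hydrogenation in which both ring alkenes should adsorb on the face opposite the axial C10 methyl (and the axial C4 methyl, as in 4,4,10-trimethyl-Δ5-octalins), so hydrogen reaches C5 and C8 from that face and sets the trans ring fusion and the C8 methyl cis to the C10 methyl, while the neutral medium should preserve the kinetically formed, epimerisable C8 centre.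

Step 11
Reactants: 16 2,4,5-trihydroxybenzaldehyde
Product: 17 2-hydroxy-4,5-bis(prop-2-en-1-yloxy)benzaldehyde
Conditions: allyl bromide (2.1 equiv), K2CO3, DMF, rt
Reagents that add atoms: allyl bromide, C=CCBr
Why: Williamson etherification in which the 2-hydroxyl, tied up in a hydrogen bond to the formyl group, is the least nucleophilic, so two equivalents of allyl bromide should alkylate only O4 and O5.

Step 12
Reactants: 17 2-hydroxy-4,5-bis(prop-2-en-1-yloxy)benzaldehyde
Product: 18 2-(methoxymethoxy)-4,5-bis(prop-2-en-1-yloxy)benzaldehyde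
Conditions: MOMCl, i-Pr2NEt, CH2Cl2, 0 °C → rt
Reagents that add atoms: chloromethyl methyl ether, COCCl
Why: Alkylation of the chelated phenol with MOMCl and a hindered amine gives an oxygen pattern in which O2' can later be freed without touching the allyl ethers on O4' and O5'.

Step 13
Reactants: 18 2-(methoxymethoxy)-4,5-bis(prop-2-en-1-yloxy)benzaldehyde
Product: 19 [2-(methoxymethoxy)-4,5-bis(prop-2-en-1-yloxy)phenyl]methanol
Conditions: NaBH4, MeOH, 0 °C
Reagents that add atoms: none
Why: Borohydride reduction of the aryl aldehyde to the benzylic alcohol.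

Step 14
Reactants: 19 [2-(methoxymethoxy)-4,5-bis(prop-2-en-1-yloxy)phenyl]methanol
Product: 20 1-(chloromethyl)-2-(methoxymethoxy)-4,5-bis(prop-2-en-1-yloxy)benzene
Conditions: PPh3, N-chlorosuccinimide (premixed), CH2Cl2, −20 → 0 °C; used at once
Reagents that add atoms: N-chlorosuccinimide, O=C1CCC(=O)N1Cl
Why: Appel-type chlorination with the preformed chlorophosphonium salt converts the benzylic alcohol into the chloride under neutral conditions that spare the MOM acetal and the electron-rich ring.

Step 15
Reactants: 20 1-(chloromethyl)-2-(methoxymethoxy)-4,5-bis(prop-2-en-1-yloxy)benzene; 15 (2S,4aS,8aS)-2,5,5,8a-tetramethyloctahydronaphthalen-1(2H)-one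
Product: 23 (1S,2S,4aS,8aS)-1-[2-(methoxymethoxy)-4,5-bis(prop-2-en-1-yloxy)benzyl]-2,5,5,8a-tetramethyldecahydronaphthalen-1-ol, via benzylmagnesium chloride 21 (not isolated), via benzylcerium dichloride 22 (not isolated)
Conditions: 20, Mg, THF, 0 °C (slow addition); then anhydrous CeCl3, −78 °C; then 15, −78 → 0 °C
Reagents that add atoms: none
Why: Organocerium addition to a hindered, enolisable ketone: the weakly basic cerium reagent 22 should add to C9 without deprotonating C8, attacking anti to the axial methyls on C8 and C10 to give the C9 carbinol shown, whose configuration is erased in the next step.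

Step 16
Reactants: 23 (1S,2S,4aS,8aS)-1-[2-(methoxymethoxy)-4,5-bis(prop-2-en-1-yloxy)benzyl]-2,5,5,8a-tetramethyldecahydronaphthalen-1-ol
Product: 25 (1E,2S,4aS,8aS)-1-[2-(methoxymethoxy)-4,5-bis(prop-2-en-1-yloxy)benzylidene]-2,5,5,8a-tetramethyldecahydronaphthalene, via sulfamate ester 24 (not isolated)
Conditions: Burgess reagent, toluene, 70 °C
Reagents that add atoms: none
Why: Burgess dehydration, a thermal syn elimination of sulfamate 24 in which only the C11 hydrogens can become syn-periplanar to the C9–O bond because H8 lies on the opposite face, so the exocyclic C9=C11 alkene should form with the aryl group turned away from quaternary C10 (E isomer) and without a carbocation that could rearrange.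

Step 17
Reactants: 25 (1E,2S,4aS,8aS)-1-[2-(methoxymethoxy)-4,5-bis(prop-2-en-1-yloxy)benzylidene]-2,5,5,8a-tetramethyldecahydronaphthalene
Product: 27 2-{(E)-[(2S,4aS,8aS)-2,5,5,8a-tetramethyloctahydronaphthalen-1(2H)-ylidene]methyl}-4,5-bis(prop-2-en-1-yloxy)phenol, via trimethylsilyl ether 26 (not isolated)
Conditions: TMSOTf, 2,2'-bipyridyl, CH2Cl2, 0 °C; then H2O
Reagents that add atoms: none
Why: Cleavage of the aromatic MOM ether with TMSOTf buffered by 2,2'-bipyridyl gives silyl ether 26, which water hydrolyses, so no protic acid meets the ortho-hydroxystyrene, which could otherwise cyclise onto C9.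

Step 18
Reactants: 27 2-{(E)-[(2S,4aS,8aS)-2,5,5,8a-tetramethyloctahydronaphthalen-1(2H)-ylidene]methyl}-4,5-bis(prop-2-en-1-yloxy)phenol
Product: 29 2-hydroxy-3-{(E)-[(2S,4aS,8aS)-2,5,5,8a-tetramethyloctahydronaphthalen-1(2H)-ylidene]methyl}-5,6-bis(prop-2-en-1-yloxy)benzaldehyde, via salicyl alcohol 28 (not isolated)
Conditions: MgCl2, Et3N, (CH2O)n, MeCN, reflux
Reagents that add atoms: formaldehyde (as paraformaldehyde), C=O
Why: Magnesium-mediated ortho-formylation (Casnati–Skattebøl reaction): the magnesium phenoxide delivers formaldehyde only to the carbon ortho to O2', C3' being the single free ortho position, and the salicyl alcohol 28 is oxidised in the flask by hydride transfer to a second formaldehyde, so neither acid nor organolithium touches the allyl ethers or the alkene.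

Step 19
Reactants: 29 2-hydroxy-3-{(E)-[(2S,4aS,8aS)-2,5,5,8a-tetramethyloctahydronaphthalen-1(2H)-ylidene]methyl}-5,6-bis(prop-2-en-1-yloxy)benzaldehyde
Product: 30 2-formyl-3,4-bis(prop-2-en-1-yloxy)-6-{(E)-[(2S,4aS,8aS)-2,5,5,8a-tetramethyloctahydronaphthalen-1(2H)-ylidene]methyl}phenyl hydrogen sulfate
Conditions: SO3·pyridine, pyridine, 50 °C
Reagents that add atoms: sulfur trioxide–pyridine complex, [O-]S(=O)(=O)[n+]1ccccc1
Why: O-Sulfation of the only free phenol with the SO3·pyridine complex gives the aryl sulfate monoester, which is stable to the mildly basic conditions of the last step.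

Step 20
Reactants: 30 2-formyl-3,4-bis(prop-2-en-1-yloxy)-6-{(E)-[(2S,4aS,8aS)-2,5,5,8a-tetramethyloctahydronaphthalen-1(2H)-ylidene]methyl}phenyl hydrogen sulfate
Product: 31 2-formyl-3,4-dihydroxy-6-{(E)-[(2S,4aS,8aS)-2,5,5,8a-tetramethyloctahydronaphthalen-1(2H)-ylidene]methyl}phenyl hydrogen sulfate
Conditions: Pd(PPh3)4 (cat.), K2CO3, MeOH (degassed), rt; then H+-form cation-exchange resin, 0 °C
Reagents that add atoms: none
Why: Palladium-catalysed deallylation (π-allylpalladium formation from the aryl allyl ethers and capture by methoxide) should free the catechol under conditions that leave the aryl sulfate, the aldehyde and the trisubstituted alkene untouched.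

**Compound list**

1 | 2,6-dimethylbenzene-1,4-diol | Cc1cc(O)cc(C)c1O | starting material
2 | 3-methylbut-2-enoic acid | CC(C)=CC(=O)O | starting material
3 | 6-hydroxy-4,4,5,7-tetramethylchroman-2-one | Cc1cc2OC(=O)CC(C)(C)c2c(C)c1O | intermediate
4 | 6-(methoxymethoxy)-4,4,5,7-tetramethylchroman-2-one | COCOc1c(C)cc2OC(=O)CC(C)(C)c2c1C | intermediate
5 | 6-(methoxymethoxy)-4,4,5,7-tetramethylchroman-2-ol (racemic) | COCOc1c(C)cc2OC(O)CC(C)(C)c2c1C | intermediate
6 | 3-[6-hydroxy-3-(methoxymethoxy)-2,4-dimethylphenyl]-3-methylbutanal (not isolated) | O=CCC(C)(C)c1c(O)cc(C)c(OCOC)c1C | intermediate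
7 | 4-(methoxymethoxy)-3,5-dimethyl-2-(2-methylpent-4-en-2-yl)phenol | C=CCC(C)(C)c1c(O)cc(C)c(OCOC)c1C | intermediate
8 | 4-(methoxymethoxy)-3,5-dimethyl-2-(2-methylpent-4-en-2-yl)phenyl trifluoromethanesulfonate | C=CCC(C)(C)c1c(OS(=O)(=O)C(F)(F)F)cc(C)c(OCOC)c1C | intermediate
9 | chlorobis(cyclopentadienyl){4-[3-(methoxymethoxy)-2,4-dimethyl-6-(trifluoromethanesulfonyloxy)phenyl]-4-methylpentyl}zirconium (not isolated) | CC(C)(CCC[Zr](Cl)(C1C=CC=C1)C1C=CC=C1)c1c(OS(=O)(=O)C(F)(F)F)cc(C)c(OCOC)c1C | intermediate
10 | 2-(5-iodo-2-methylpentan-2-yl)-4-(methoxymethoxy)-3,5-dimethylphenyl trifluoromethanesulfonate | CC(C)(CCCI)c1c(OS(=O)(=O)C(F)(F)F)cc(C)c(OCOC)c1C | intermediate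
11 | 4-hydroxy-2-(5-iodo-2-methylpentan-2-yl)-3,5-dimethylphenyl trifluoromethanesulfonate | CC(C)(CCCI)c1c(OS(=O)(=O)C(F)(F)F)cc(C)c(O)c1C | intermediate
12 | O-allyl-N-(9-anthracenylmethyl)cinchonidinium or -cinchoninium 3-(5-iodo-2-methylpentan-2-yl)-2,6-dimethyl-4-(trifluoromethanesulfonyloxy)phenoxide (ion pair, not isolated; cation stereocentres left unspecified in the SMILES) | CC(C)(CCCI)c1c(OS(=O)(=O)C(F)(F)F)cc(C)c([O-])c1C.C=CC1C[N+]2(Cc3c4ccccc4cc4ccccc34)CCC1CC2C(OCC=C)c1ccnc2ccccc12 | intermediate
13 | (4aS)-3,4a,8,8-tetramethyl-4-oxo-4,4a,5,6,7,8-hexahydronaphthalen-1-yl trifluoromethanesulfonate | CC1=CC(OS(=O)(=O)C(F)(F)F)=C2C(C)(C)CCC[C@]2(C)C1=O | intermediate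
14 | (8aS)-2,5,5,8a-tetramethyl-6,7,8,8a-tetrahydronaphthalen-1(5H)-one | CC1=CC=C2C(C)(C)CCC[C@]2(C)C1=O | intermediate
15 | (2S,4aS,8aS)-2,5,5,8a-tetramethyloctahydronaphthalen-1(2H)-one | C[C@H]1CC[C@H]2C(C)(C)CCC[C@]2(C)C1=O | intermediate
16 | 2,4,5-trihydroxybenzaldehyde | O=Cc1cc(O)c(O)cc1O | starting material
17 | 2-hydroxy-4,5-bis(prop-2-en-1-yloxy)benzaldehyde | O=Cc1cc(OCC=C)c(OCC=C)cc1O | intermediate
18 | 2-(methoxymethoxy)-4,5-bis(prop-2-en-1-yloxy)benzaldehyde | O=Cc1cc(OCC=C)c(OCC=C)cc1OCOC | intermediate
19 | [2-(methoxymethoxy)-4,5-bis(prop-2-en-1-yloxy)phenyl]methanol | OCc1cc(OCC=C)c(OCC=C)cc1OCOC | intermediate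
20 | 1-(chloromethyl)-2-(methoxymethoxy)-4,5-bis(prop-2-en-1-yloxy)benzene | ClCc1cc(OCC=C)c(OCC=C)cc1OCOC | intermediate
21 | [2-(methoxymethoxy)-4,5-bis(prop-2-en-1-yloxy)benzyl]magnesium chloride (not isolated) | Cl[Mg]Cc1cc(OCC=C)c(OCC=C)cc1OCOC | intermediate
22 | [2-(methoxymethoxy)-4,5-bis(prop-2-en-1-yloxy)benzyl]cerium dichloride (not isolated) | Cl[Ce](Cl)Cc1cc(OCC=C)c(OCC=C)cc1OCOC | intermediate
23 | (1S,2S,4aS,8aS)-1-[2-(methoxymethoxy)-4,5-bis(prop-2-en-1-yloxy)benzyl]-2,5,5,8a-tetramethyldecahydronaphthalen-1-ol | C[C@H]1CC[C@H]2C(C)(C)CCC[C@]2(C)[C@]1(O)Cc1cc(OCC=C)c(OCC=C)cc1OCOC | intermediate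
24 | methyl N-({(1S,2S,4aS,8aS)-1-[2-(methoxymethoxy)-4,5-bis(prop-2-en-1-yloxy)benzyl]-2,5,5,8a-tetramethyldecahydronaphthalen-1-yl}oxysulfonyl)carbamate, formed as its triethylammonium salt (not isolated) | C[C@H]1CC[C@H]2C(C)(C)CCC[C@]2(C)[C@]1(OS(=O)(=O)NC(=O)OC)Cc1cc(OCC=C)c(OCC=C)cc1OCOC | intermediate
25 | (1E,2S,4aS,8aS)-1-[2-(methoxymethoxy)-4,5-bis(prop-2-en-1-yloxy)benzylidene]-2,5,5,8a-tetramethyldecahydronaphthalene | C[C@H]1CC[C@H]2C(C)(C)CCC[C@]2(C)/C1=C/c1cc(OCC=C)c(OCC=C)cc1OCOC | intermediate
26 | trimethyl(2-{(E)-[(2S,4aS,8aS)-2,5,5,8a-tetramethyloctahydronaphthalen-1(2H)-ylidene]methyl}-4,5-bis(prop-2-en-1-yloxy)phenoxy)silane (not isolated) | C[C@H]1CC[C@H]2C(C)(C)CCC[C@]2(C)/C1=C/c1cc(OCC=C)c(OCC=C)cc1O[Si](C)(C)C | intermediate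
27 | 2-{(E)-[(2S,4aS,8aS)-2,5,5,8a-tetramethyloctahydronaphthalen-1(2H)-ylidene]methyl}-4,5-bis(prop-2-en-1-yloxy)phenol | C[C@H]1CC[C@H]2C(C)(C)CCC[C@]2(C)/C1=C/c1cc(OCC=C)c(OCC=C)cc1O | intermediate
28 | 2-(hydroxymethyl)-6-{(E)-[(2S,4aS,8aS)-2,5,5,8a-tetramethyloctahydronaphthalen-1(2H)-ylidene]methyl}-3,4-bis(prop-2-en-1-yloxy)phenol (not isolated) | C[C@H]1CC[C@H]2C(C)(C)CCC[C@]2(C)/C1=C/c1cc(OCC=C)c(OCC=C)c(CO)c1O | intermediate
29 | 2-hydroxy-3-{(E)-[(2S,4aS,8aS)-2,5,5,8a-tetramethyloctahydronaphthalen-1(2H)-ylidene]methyl}-5,6-bis(prop-2-en-1-yloxy)benzaldehyde | C[C@H]1CC[C@H]2C(C)(C)CCC[C@]2(C)/C1=C/c1cc(OCC=C)c(OCC=C)c(C=O)c1O | intermediate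
30 | 2-formyl-3,4-bis(prop-2-en-1-yloxy)-6-{(E)-[(2S,4aS,8aS)-2,5,5,8a-tetramethyloctahydronaphthalen-1(2H)-ylidene]methyl}phenyl hydrogen sulfate | C[C@H]1CC[C@H]2C(C)(C)CCC[C@]2(C)/C1=C/c1cc(OCC=C)c(OCC=C)c(C=O)c1OS(=O)(=O)O | intermediate
31 | 2-formyl-3,4-dihydroxy-6-{(E)-[(2S,4aS,8aS)-2,5,5,8a-tetramethyloctahydronaphthalen-1(2H)-ylidene]methyl}phenyl hydrogen sulfate | C[C@H]1CC[C@H]2C(C)(C)CCC[C@]2(C)/C1=C/c1cc(O)c(O)c(C=O)c1OS(=O)(=O)O | target

**Step count**

Total: 20 steps. Longest linear sequence: 16 steps (steps 1–10 and 15–20, from 1 to 31); the benzyl branch (steps 11–14) joins at step 15.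

**Steps most likely to fail**

1. Step 8 (the new method). The ion pair may discriminate the two faces of the phenoxide poorly, and ipso attack at C6 or intermolecular O-alkylation may compete with closure at C10. Fallback with known chemistry: starting from 11, ring A is closed with an achiral base (KOt-Bu, t-BuOH/THF, high dilution), the established base-mediated intramolecular C-alkylation of a 2,6-disubstituted phenoxide. This gives racemic 3,4a,8,8-tetramethyl-4-oxo-4,4a,5,6,7,8-hexahydronaphthalen-1-yl trifluoromethanesulfonate F1. Its enantiomers are separated by preparative chromatography on a polysaccharide-based chiral stationary phase; the (S) enantiomer is 13 and the route resumes at step 9.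

2. Step 10. Hydrogen may reach C5=C6 or C7=C8 from the wrong face, the hindered C5=C6 alkene may resist reduction, and the C8 centre may epimerise through the enol towards the more stable equatorial methyl. Fallback: starting from 14, a dissolving-metal reduction (Li, NH3, THF, one equivalent of t-BuOH, −78 °C, solid NH4Cl quench) reduces the linear dienone in the 1,6 sense. Axial protonation at C5 gives the trans ring fusion, and kinetic protonation of the dienolate at C8 from the face opposite the C10 methyl gives the β,γ-unsaturated ketone (2S,4aS,8aS)-2,5,5,8a-tetramethyl-4a,5,6,7,8,8a-hexahydronaphthalen-1(2H)-one F2. Its unhindered disubstituted C6=C7 alkene is then hydrogenated under mild conditions (H2, 1 bar, Pd/C, EtOAc) to return to 15.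

3. Step 15. Magnesium insertion into the electron-rich benzylic chloride may be overtaken by Wurtz homocoupling, so that too little nucleophile reaches the hindered ketone. Fallback: the benzylic anion is made by transmetalation instead of reductive insertion. Starting from 20, displacement of chloride with Bu3SnLi (THF, −78 °C) gives the storable tributyl{[2-(methoxymethoxy)-4,5-bis(prop-2-en-1-yloxy)phenyl]methyl}stannane F3. Tin–lithium exchange with n-BuLi at −78 °C then gives {[2-(methoxymethoxy)-4,5-bis(prop-2-en-1-yloxy)phenyl]methyl}lithium F4 free of the chloride. Transmetalation with CeCl3 leads to 22, and addition to 15 returns to 23.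

**Further compounds**

F1 | step 8 | racemic 3,4a,8,8-tetramethyl-4-oxo-4,4a,5,6,7,8-hexahydronaphthalen-1-yl trifluoromethanesulfonate | CC1=CC(OS(=O)(=O)C(F)(F)F)=C2C(C)(C)CCCC2(C)C1=O
F2 | step 10 | (2S,4aS,8aS)-2,5,5,8a-tetramethyl-4a,5,6,7,8,8a-hexahydronaphthalen-1(2H)-one | C[C@H]1C=C[C@H]2C(C)(C)CCC[C@]2(C)C1=O
F3 | step 15 | tributyl{[2-(methoxymethoxy)-4,5-bis(prop-2-en-1-yloxy)phenyl]methyl}stannane | CCCC[Sn](CCCC)(CCCC)Cc1cc(OCC=C)c(OCC=C)cc1OCOC
F4 | step 15 | {[2-(methoxymethoxy)-4,5-bis(prop-2-en-1-yloxy)phenyl]methyl}lithium | [Li]Cc1cc(OCC=C)c(OCC=C)cc1OCOC
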